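**Retrosynthetic overview**

1. Target ⇒ (debenzylation, acetonide removal) 5,6-O-isopropylidene-3'-O-benzyl chlorohydrin ⇒ (C7–C8 disconnection, intramolecular vinylogous chloro-aldol addition) a 2-(chloromethyl)-4-pyranone whose C3 carries a (4S,5S)-dioxolane-4-carbaldehyde.
2. Enabling feature: C8 stands on C8a of the 4-pyranone ring, so C8–C8a=C4a–C4=O is a vinylogous α-chloro ketone and C8 a latent nucleophile, while the carbinol carbon C7 is a latent aldehyde; the trans C8–Cl/C7–OH pair is an aldol (interrupted Darzens) retron.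
3. The carbons C8–C8a–C4a–C5–C6–C7 form an unbranched chain that maps onto a 3-deoxy-hex-2-ulose: pyranone aldehyde ⇒ primary alcohol ⇒ acylketene (from a 6-(2-arylethyl)dioxinone) + 1-C-(chloromethyl)-3,4-O-isopropylidene-D-arabinal, whose C3/C4 become C5/C6 (S,S) and whose ring oxygen becomes the C7 hydroxyl.
4. Glycal ⇐ 3,4-di-O-acetyl-D-arabinal (deacetylation, acetonide, C1-lithiation/hydroxymethylation, chlorination); dioxinone ⇐ 2,2,6-trimethyl-4H-1,3-dioxin-4-one + 3-(benzyloxy)-4-methoxybenzyl bromide.
5. Order of ring formation: aryl ring bought; pyranone ring in step 7 (hetero-Diels–Alder reaction, aromatized by opening the sugar ring); carbocycle last, in step 9.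

Key step: step 9

Remark: all intermediates are described with the chromone numbering of the target (O1, C2, C3, C4, C4a, C5–C8, C8a) unless "sugar numbering" is stated; compounds 1, 3 and 6 are taken to be commercial.

Step 1
Reactants: 1 [3-(benzyloxy)-4-methoxyphenyl]methanol
Product: 2 2-(benzyloxy)-4-(bromomethyl)-1-methoxybenzene
Conditions: PBr3 (0.4 equiv), Et2O, 0 °C → rt
Reagents that add atoms: phosphorus tribromide, BrP(Br)Br
Why: Bromination of a benzylic alcohol with PBr3 (phosphite ester, then SN2 displacement by bromide) should be clean on this electron-rich benzyl alcohol, and the aryl benzyl and methyl ethers are inert at 0 °C.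

Step 2
Reactants: 3 2,2,6-trimethyl-4H-1,3-dioxin-4-one; 2 2-(benzyloxy)-4-(bromomethyl)-1-methoxybenzene
Product: 5 6-{2-[3-(benzyloxy)-4-methoxyphenyl]ethyl}-2,2-dimethyl-4H-1,3-dioxin-4-one, via lithium dienolate 4 (not isolated)
Conditions: LiN(iPr)2 (1.1 equiv), THF, −78 °C; then 2, DMPU, −78 → −40 °C
Reagents that add atoms: none
Why: Vinylogous (γ) enolate alkylation, in which LiN(iPr)2 removes a hydrogen of the 6-methyl group and the lithium dienolate is alkylated at its γ-carbon by the reactive benzylic bromide, is the usual entry to 6-substituted dioxinones.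

Step 3
Reactants: 6 3,4-di-O-acetyl-D-arabinal
Product: 7 D-arabinal (1,5-anhydro-2-deoxy-D-erythro-pent-1-enitol)
Conditions: NaOMe (cat.), MeOH, rt
Reagents that add atoms: none
Why: Zemplén transesterification should remove both acetates under catalytic NaOMe without touching the base-stable enol ether or the two stereocenters.

Step 4
Reactants: 7 D-arabinal
Product: 8 3,4-O-isopropylidene-D-arabinal
Conditions: 2-methoxypropene (1.5 equiv), pyridinium p-toluenesulfonate (cat.), DMF, 0 °C
Reagents that add atoms: 2-methoxypropene, COC(C)=C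
Why: Kinetic acetonide formation (acetal exchange) on the cis-3,4-diol under weak acid at 0 °C should close the cis-fused dioxolane before the enol ether can add alcohol or undergo Ferrier rearrangement, with C3 and C4 untouched.

Step 5
Reactants: 8 3,4-O-isopropylidene-D-arabinal
Product: 10 1-C-(hydroxymethyl)-3,4-O-isopropylidene-D-arabinal (2,6-anhydro-3-deoxy-4,5-O-isopropylidene-D-erythro-hex-2-enitol), via 1-lithio glycal 9 (not isolated)
Conditions: tBuLi (3 equiv), THF, −78 → 0 °C; then CH2O (gas from cracked paraformaldehyde), −78 °C → rt; H2O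
Reagents that add atoms: formaldehyde, C=O
Why: C1-lithiation of a glycal (vinylic deprotonation next to the ring oxygen by tBuLi) followed by 1,2-addition of the vinyllithium to formaldehyde should install the future C8 as a hydroxymethyl group without creating a stereocenter.

Step 6
Reactants: 10 1-C-(hydroxymethyl)-3,4-O-isopropylidene-D-arabinal
Product: 12 1-C-(chloromethyl)-3,4-O-isopropylidene-D-arabinal, via mesylate 11 (not isolated)
Conditions: MsCl (1.2 equiv), 2,4,6-collidine (2 equiv), LiCl (3 equiv), DMF, 0 °C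
Reagents that add atoms: lithium chloride, [Li+].[Cl-]
Why: Mesylation followed by SN2 displacement with chloride in DMF under buffered, non-acidic conditions should convert the allylic primary alcohol into the chloride without ionizing the enol ether or the acetonide.

Step 7
Reactants: 5 6-{2-[3-(benzyloxy)-4-methoxyphenyl]ethyl}-2,2-dimethyl-4H-1,3-dioxin-4-one; 12 1-C-(chloromethyl)-3,4-O-isopropylidene-D-arabinal
Product: 15 6-{2-[3-(benzyloxy)-4-methoxyphenyl]ethyl}-2-(chloromethyl)-3-[(4S,5R)-5-(hydroxymethyl)-2,2-dimethyl-1,3-dioxolan-4-yl]-4H-pyran-4-one, via acylketene 13 (not isolated), via cycloadduct 14 (not isolated)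
Conditions: 5 added slowly to 12 (1.5 equiv), toluene, 110 °C; then p-toluenesulfonic acid monohydrate (TsOH·H2O, 10 mol %), CH2Cl2, 0 °C → rt
Reagents that add atoms: none
Why: Thermal retro-[4+2] of the dioxinone releases acetone and acylketene 13, which should undergo an inverse-electron-demand hetero-Diels–Alder reaction with the electron-rich enol ether (ketene carbon to the nucleophilic C2, acyl oxygen to C1, sugar numbering, anti to the acetonide), after which acid ionizes the ketal of 14 and eliminates across C1–C2 so that the sugar ring opens, the 4-pyranone aromatizes and the former ring oxygen becomes the primary hydroxyl, while C3 and C4 of the sugar are carried over unchanged as C5 and C6.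

Step 8
Reactants: 15 6-{2-[3-(benzyloxy)-4-methoxyphenyl]ethyl}-2-(chloromethyl)-3-[(4S,5R)-5-(hydroxymethyl)-2,2-dimethyl-1,3-dioxolan-4-yl]-4H-pyran-4-one
Product: 16 (4S,5S)-5-{6-[2-(3-benzyloxy-4-methoxyphenyl)ethyl]-2-(chloromethyl)-4-oxo-4H-pyran-3-yl}-2,2-dimethyl-1,3-dioxolane-4-carbaldehyde
Conditions: Dess–Martin periodinane (1.3 equiv), CH2Cl2, 0 °C → rt
Reagents that add atoms: none
Why: Dess–Martin oxidation of the primary alcohol to the aldehyde under non-basic conditions should avoid epimerization of the α-alkoxy center C6 and leave the reactive chloromethyl group alone.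

Step 9
Reactants: 16 (4S,5S)-5-{6-[2-(3-benzyloxy-4-methoxyphenyl)ethyl]-2-(chloromethyl)-4-oxo-4H-pyran-3-yl}-2,2-dimethyl-1,3-dioxolane-4-carbaldehyde
Product: 18 5,6-O-isopropylidene-3'-O-benzyl derivative of the target (2-{2-[3-(benzyloxy)-4-methoxyphenyl]ethyl}-8-chloro-7-hydroxy-5,6-(isopropylidenedioxy)-5,6,7,8-tetrahydro-4H-chromen-4-one; O5/O6/O7 all cis; Cl trans to 7-OH; absolute configuration as in 19), via titanium dienolate 17 (not isolated)
Conditions: TiCl4 (2.2 equiv), iPr2NEt (1.2 equiv), CH2Cl2, −78 → −40 °C; aq. NH4Cl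
Reagents that add atoms: none
Why: Proposed new method: TiCl4 binds the most Lewis-basic site, the pyranone oxygen O4, which makes the chloromethyl hydrogens at C8 (vinylogous to C4=O through C8a=C4a and α to chlorine) acidic enough for iPr2NEt; the resulting trichlorotitanium dienolate 17 (exocyclic C8=C8a) adds through C8 to the TiCl4-activated C7 aldehyde, and the titanium alkoxide formed does not displace chloride, so the reaction should stop at the chlorohydrin (an interrupted vinylogous Darzens reaction). The closest known reaction types are the TiCl4/amine soft-enolization aldol reaction, the lateral (vinylogous) aldol reaction of metalated 2-alkyl-4-pyranones, and chloro-aldol reactions of α-chloro carbonyl compounds that are stopped at the chlorohydrin. The carbocycle closes in a 6-(enolendo)-exo-trig aldol mode, which Baldwin's rules for enolates favour. C8 is controlled by the dienolate geometry and the ring: allylic 1,3-strain with the C5 substituent on C4a places chlorine on the side of O1, so that it becomes pseudo-equatorial, and the antiperiplanar open transition state puts O7 equatorial and therefore trans to chlorine. C7 is controlled by the cis-acetonide at C5/C6: chelation of titanium between O4 and O5 holds O5 in the pyranone plane and O6 axial, and the α-chelate between O6 and the aldehyde oxygen then exposes the aldehyde face that gives the 6,7-cis alcohol. The step needs site-selective enolization at C8 in the presence of the epimerizable aldehyde α-hydrogen at C6, which the much higher acidity of the titanium-bound chloromethylpyranone at −78 °C and the non-nucleophilic amine (no quaternization of the chloride) should secure.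

Step 10
Reactants: 18 5,6-O-isopropylidene-3'-O-benzyl derivative of the target
Product: 19 (5S,6S,7S,8R)-8-chloro-5,6,7-trihydroxy-2-[2-(3-hydroxy-4-methoxyphenyl)ethyl]-5,6,7,8-tetrahydro-4H-chromen-4-one (CNP0362174.1)
Conditions: BCl3 (6 equiv), C6HMe5 (3 equiv), CH2Cl2, −78 → −20 °C; then MeOH, −78 °C → rt
Reagents that add atoms: none
Why: Lewis-acid debenzylation with BCl3 and pentamethylbenzene as benzyl cation scavenger (Friedel–Crafts capture) should cleave the aryl benzyl ether without hydrogenolysis of the C8 chlorine and without attacking the aryl methyl ether, and the methanolic HCl formed on the quench removes the acetonide by acetal exchange, while the four stereocenters are not ionized because the BCl3-bound pyranone is strongly electron-poor.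

**Compound list**

1 | [3-(benzyloxy)-4-methoxyphenyl]methanol | COc1ccc(CO)cc1OCc1ccccc1 | starting material
2 | 2-(benzyloxy)-4-(bromomethyl)-1-methoxybenzene | COc1ccc(CBr)cc1OCc1ccccc1 | intermediate
3 | 2,2,6-trimethyl-4H-1,3-dioxin-4-one | CC1=CC(=O)OC(C)(C)O1 | starting material
4 | lithium dienolate of 3 (lithium 2,2-dimethyl-6-methylidene-6H-1,3-dioxin-4-olate) | C=C1C=C(O[Li])OC(C)(C)O1 | intermediate
5 | 6-{2-[3-(benzyloxy)-4-methoxyphenyl]ethyl}-2,2-dimethyl-4H-1,3-dioxin-4-one | COc1ccc(CCC2=CC(=O)OC(C)(C)O2)cc1OCc1ccccc1 | intermediate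
6 | 3,4-di-O-acetyl-D-arabinal | C1=C[C@H](OC(C)=O)[C@H](OC(C)=O)CO1 | starting material
7 | D-arabinal (1,5-anhydro-2-deoxy-D-erythro-pent-1-enitol) | C1=C[C@H](O)[C@H](O)CO1 | intermediate
8 | 3,4-O-isopropylidene-D-arabinal | C1=C[C@@H]2OC(C)(C)O[C@@H]2CO1 | intermediate
9 | 1-lithio-3,4-O-isopropylidene-D-arabinal | [Li]C1=C[C@@H]2OC(C)(C)O[C@@H]2CO1 | intermediate
10 | 1-C-(hydroxymethyl)-3,4-O-isopropylidene-D-arabinal (2,6-anhydro-3-deoxy-4,5-O-isopropylidene-D-erythro-hex-2-enitol) | OCC1=C[C@@H]2OC(C)(C)O[C@@H]2CO1 | intermediate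
11 | methanesulfonate of 10 | CS(=O)(=O)OCC1=C[C@@H]2OC(C)(C)O[C@@H]2CO1 | intermediate
12 | 1-C-(chloromethyl)-3,4-O-isopropylidene-D-arabinal | ClCC1=C[C@@H]2OC(C)(C)O[C@@H]2CO1 | intermediate
13 | acylketene 5-[3-(benzyloxy)-4-methoxyphenyl]-3-oxopent-1-en-1-one | COc1ccc(CCC(=O)C=C=O)cc1OCc1ccccc1 | intermediate
14 | hetero-Diels–Alder adduct of 13 and 12: 2,3-dihydro-4-pyranone cis-fused across C1–C2 of the glycal (ketal carbon = sugar C1 bearing CH2Cl; new bonds anti to the acetonide) | ClC[C@]12OC(CCc3ccc(OC)c(OCc4ccccc4)c3)=CC(=O)[C@H]1[C@@H]5OC(C)(C)O[C@@H]5CO2 | intermediate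
15 | 6-{2-[3-(benzyloxy)-4-methoxyphenyl]ethyl}-2-(chloromethyl)-3-[(4S,5R)-5-(hydroxymethyl)-2,2-dimethyl-1,3-dioxolan-4-yl]-4H-pyran-4-one | COc1ccc(CCc2cc(=O)c([C@@H]3OC(C)(C)O[C@@H]3CO)c(CCl)o2)cc1OCc1ccccc1 | intermediate
16 | (4S,5S)-5-{6-[2-(3-benzyloxy-4-methoxyphenyl)ethyl]-2-(chloromethyl)-4-oxo-4H-pyran-3-yl}-2,2-dimethyl-1,3-dioxolane-4-carbaldehyde | COc1ccc(CCc2cc(=O)c([C@@H]3OC(C)(C)O[C@@H]3C=O)c(CCl)o2)cc1OCc1ccccc1 | intermediate
17 | trichlorotitanium dienolate of 16: 2-(chloromethylidene)-4-(trichlorotitanoxy)-2H-pyran, chlorine on the side of O1 | COc1ccc(CCC2=CC(O[Ti](Cl)(Cl)Cl)=C([C@@H]3OC(C)(C)O[C@@H]3C=O)/C(=C/Cl)O2)cc1OCc1ccccc1 | intermediate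
18 | 2-{2-[3-(benzyloxy)-4-methoxyphenyl]ethyl}-8-chloro-7-hydroxy-5,6-(isopropylidenedioxy)-5,6,7,8-tetrahydro-4H-chromen-4-one (O5, O6, O7 all cis; Cl trans to 7-OH; configuration as in 19) | COc1ccc(CCc2cc(=O)c3c(o2)[C@H](Cl)[C@@H](O)[C@H]4OC(C)(C)O[C@@H]34)cc1OCc1ccccc1 | intermediate
19 | (5S,6S,7S,8R)-8-chloro-5,6,7-trihydroxy-2-[2-(3-hydroxy-4-methoxyphenyl)ethyl]-5,6,7,8-tetrahydro-4H-chromen-4-one | COc1ccc(CCc2cc(=O)c3c(o2)[C@H](Cl)[C@@H](O)[C@@H](O)[C@H]3O)cc1O | target

**Step count and risks**

Total step count: 10. Longest linear sequence: 8 steps (6 → 19, steps 3 to 10).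

Steps most likely to fail:

Step 9 (Proposed new method). What may go wrong: attack on the wrong aldehyde face at C7 or the wrong relative orientation at C8 (poor diastereofacial selectivity), enolization of the aldehyde at C6 with loss of the cis-dioxolane configuration, or epoxide closure of the chlorohydrin. The fallback uses known reactions only, sets out from 16 and comes back to the route at 19. PPh3 in MeCN at 50 °C converts 16 into the phosphonium chloride F1. K2CO3 in CH2Cl2/H2O forms the pyranone-stabilized ylide, which closes the same C7–C8 bond by an intramolecular Wittig reaction to the 7,8-alkene acetonide F2. Aqueous AcOH removes the acetonide to give the cis-5,6-diol F3. Epoxidation directed by the allylic 6-hydroxyl (VO(acac)2, tBuOOH) gives the 7,8-epoxide F4 on the face of O6. HCl in Et2O opens the epoxide at C8 (next to the pyranone ring, remote from the C6 oxygen) with inversion to the trans-chlorohydrin F5. BCl3/pentamethylbenzene then removes the benzyl ether to give 19.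

Step 7. What may go wrong: dimerization of the acylketene outruns its cycloaddition to the hindered, inductively deactivated enol ether, or the acetonide migrates to the freed primary hydroxyl in the acid stage. The fallback sets out from 5 and 12 and comes back at 15; it builds the same 1,3-dicarbonyl array stepwise by polar reactions. Compound 5 is hydrolysed and decarboxylated (H2O, toluene, 110 °C) to the methyl ketone F6. Compound 12 is formylated at C2 (sugar numbering) under Vilsmeier–Haack conditions (POCl3, DMF) to the 2-C-formyl glycal F7. The kinetic lithium enolate of F6 (LiN(iPr)2, THF, −78 °C) adds to F7 to give the β-hydroxy ketone F8 (both carbinol epimers serve). Dess–Martin oxidation gives the 1,3-diketone F9. Catalytic TsOH·H2O then closes the pyranone by addition–elimination at C1 with opening of the sugar ring, giving 15.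

Step 6. What may go wrong: ionization or hydrolysis of the 2-alkoxyallyl chloride during work-up, or its decomposition on heating in step 7. The fallback sets out from 8 and comes back at 15; the chlorine is introduced only after the pyranone is made. The C1-lithio glycal from 8 (tBuLi) is quenched with MeI to the 1-C-methyl glycal F10. Cycloaddition and aromatization with 5 under the conditions of step 7 give the 2-methylpyranone alcohol F11. Double deprotonation (LiN(SiMe3)2, 2.2 equiv, THF, −78 °C; alkoxide and lateral dienolate of the 2-methyl group) and quench with C2Cl6 chlorinate the methyl group to give 15.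

Further compounds
F1 | step 9 | {[6-{2-[3-(benzyloxy)-4-methoxyphenyl]ethyl}-3-[(4S,5S)-5-formyl-2,2-dimethyl-1,3-dioxolan-4-yl]-4-oxo-4H-pyran-2-yl]methyl}triphenylphosphonium chloride | COc1ccc(CCc2cc(=O)c([C@@H]3OC(C)(C)O[C@@H]3C=O)c(C[P+](c3ccccc3)(c3ccccc3)c3ccccc3)o2)cc1OCc1ccccc1.[Cl-]
F2 | step 9 | 2-{2-[3-(benzyloxy)-4-methoxyphenyl]ethyl}-5,6-(isopropylidenedioxy)-5,6-dihydro-4H-chromen-4-one (7,8-alkene, cis-acetonide, configuration at C5/C6 as in 18) | COc1ccc(CCc2cc(=O)c3c(o2)C=C[C@H]4OC(C)(C)O[C@@H]34)cc1OCc1ccccc1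
F3 | step 9 | 2-{2-[3-(benzyloxy)-4-methoxyphenyl]ethyl}-5,6-dihydroxy-5,6-dihydro-4H-chromen-4-one (cis-5,6-diol, 7,8-alkene) | COc1ccc(CCc2cc(=O)c3c(o2)C=C[C@@H](O)[C@H]3O)cc1OCc1ccccc1
F4 | step 9 | 2-{2-[3-(benzyloxy)-4-methoxyphenyl]ethyl}-7,8-epoxy-5,6-dihydroxy-5,6,7,8-tetrahydro-4H-chromen-4-one (epoxide cis to the 5,6-diol) | COc1ccc(CCc2cc(=O)c3c(o2)[C@H]5O[C@H]5[C@@H](O)[C@H]3O)cc1OCc1ccccc1
F5 | step 9 | (5S,6S,7S,8R)-2-{2-[3-(benzyloxy)-4-methoxyphenyl]ethyl}-8-chloro-5,6,7-trihydroxy-5,6,7,8-tetrahydro-4H-chromen-4-one | COc1ccc(CCc2cc(=O)c3c(o2)[C@H](Cl)[C@@H](O)[C@@H](O)[C@H]3O)cc1OCc1ccccc1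
F6 | step 7 | 4-[3-(benzyloxy)-4-methoxyphenyl]butan-2-one | COc1ccc(CCC(C)=O)cc1OCc1ccccc1
F7 | step 7 | 1-C-(chloromethyl)-2-C-formyl-3,4-O-isopropylidene-D-arabinal | ClCC1=C(C=O)[C@@H]2OC(C)(C)O[C@@H]2CO1
F8 | step 7 | β-hydroxy ketone from F6 and F7 (aldol adduct, mixture of carbinol epimers) | ClCC1=C(C(O)CC(=O)CCc3ccc(OC)c(OCc4ccccc4)c3)[C@@H]2OC(C)(C)O[C@@H]2CO1
F9 | step 7 | 1,3-diketone from F8 (2-C-(β-ketoacyl) glycal) | ClCC1=C(C(=O)CC(=O)CCc3ccc(OC)c(OCc4ccccc4)c3)[C@@H]2OC(C)(C)O[C@@H]2CO1
F10 | step 6 | 1-C-methyl-3,4-O-isopropylidene-D-arabinal | CC1=C[C@@H]2OC(C)(C)O[C@@H]2CO1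
F11 | step 6 | 6-{2-[3-(benzyloxy)-4-methoxyphenyl]ethyl}-3-[(4S,5R)-5-(hydroxymethyl)-2,2-dimethyl-1,3-dioxolan-4-yl]-2-methyl-4H-pyran-4-one | COc1ccc(CCc2cc(=O)c([C@@H]3OC(C)(C)O[C@@H]3CO)c(C)o2)cc1OCc1ccccc1
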